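**Retrosynthetic overview**

- Ring A is the dimethoxy ring: C1 carries the CH2CH2 chain to ring B, C2 the C7 benzyl carbon to ring C, C3 and C5 the OMe groups, and C4 and C6 are CH. It is the only ring built; rings B and C are bought as benzyl-protected phenols.
- Feature: ring A is a latent cyclohexane-1,3-dione. C3(O) and C5(O) are its carbonyls, C7–C2–C3(O)–C4 is an α-benzylacetone unit, C1 with its chain is an aldehyde carbon, and C5(O)–C6 is a malonate.
- Target 15 ⇐ bis-benzyl ether 14 (hydrogenolysis) ⇐ dione 13 (iodine–methanol aromatization, which installs both OMe groups) ⇐ dione ester 11 (hydrolysis, decarboxylation).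
- 11 ⇐ enone 8 + dimethyl malonate 9: Michael addition forms C1–C6 and Claisen closure forms C4–C5, closing ring A.
- 8 ⇐ aldehyde 4 (from acid 1) + α-benzylated β-ketophosphonate 7 (from 5 and 6) by Horner–Wadsworth–Emmons olefination, which places the benzyl group on the enone α-carbon with no regiochemical ambiguity.

Key step: step 6

Remark: the target has no stereocentre, so the requirement of a single enantiomer is met by the achiral compound itself. Intermediates 7 and 10–13 are racemic, and their stereocentres vanish on olefination or aromatization.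

**Route**

Step 1
Reactants: 1 3-(3-hydroxyphenyl)propanoic acid
Product: 2 benzyl 3-[3-(benzyloxy)phenyl]propanoate
Conditions: BnBr (2.3 equiv), K2CO3 (2.5 equiv), DMF, 60 °C
Reagents that add atoms: benzyl bromide, BrCc1ccccc1
Why: Carbonate forms the phenoxide and the carboxylate, and both are benzylated by SN2 displacement (Williamson etherification and carboxylate O-alkylation), so one operation protects the phenol and gives a reducible ester.

Step 2
Reactants: 2 benzyl 3-[3-(benzyloxy)phenyl]propanoate
Product: 3 3-[3-(benzyloxy)phenyl]propan-1-ol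
Conditions: LiAlH4, THF, 0 °C → rt; aqueous NaOH work-up
Reagents that add atoms: none
Why: Hydride reduction of the ester gives the primary alcohol while the aryl benzyl ether is inert; the benzyl alcohol set free is removed on silica.

Step 3
Reactants: 3 3-[3-(benzyloxy)phenyl]propan-1-ol
Product: 4 3-[3-(benzyloxy)phenyl]propanal
Conditions: TEMPO (10 mol %), PhI(OAc)2 (1.1 equiv), CH2Cl2, rt
Reagents that add atoms: none
Why: The oxoammonium (TEMPO/PhI(OAc)2) oxidation of a primary alcohol stops at the aldehyde and does not touch the benzyl ether.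

Step 4
Reactants: 5 dimethyl (2-oxopropyl)phosphonate; 6 1-(benzyloxy)-4-(chloromethyl)benzene
Product: 7 dimethyl {1-[4-(benzyloxy)phenyl]-3-oxobutan-2-yl}phosphonate (racemic)
Conditions: 5 (1.3 equiv), NaH (1.25 equiv), THF, 0 °C; then 6 (1.0 equiv), NaI (10 mol %), rt → 50 °C
Reagents that add atoms: none
Why: The sodium enolate of the β-ketophosphonate is C-alkylated at its doubly activated carbon by the reactive benzylic chloride (SN2 alkylation of an active methylene compound with iodide catalysis), the excess of 5 suppressing dialkylation; the new stereocentre is racemic and disappears in step 5.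

Step 5
Reactants: 7 dimethyl {1-[4-(benzyloxy)phenyl]-3-oxobutan-2-yl}phosphonate; 4 3-[3-(benzyloxy)phenyl]propanal
Product: 8 (E)-3-[4-(benzyloxy)benzyl]-6-[3-(benzyloxy)phenyl]hex-3-en-2-one
Conditions: NaH (1.1 equiv), THF, 0 °C; then 4, rt → 50 °C
Reagents that add atoms: none
Why: Horner–Wadsworth–Emmons olefination by the preformed α-substituted phosphonate anion gives the trisubstituted enone, the E isomer (acetyl trans to the chain) being expected to predominate; any Z isomer is carried on because the alkene geometry is erased in step 6.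

Step 6
Reactants: 8 (E)-3-[4-(benzyloxy)benzyl]-6-[3-(benzyloxy)phenyl]hex-3-en-2-one; 9 dimethyl malonate
Product: 11 methyl 3-[4-(benzyloxy)benzyl]-2-{2-[3-(benzyloxy)phenyl]ethyl}-4,6-dioxocyclohexane-1-carboxylate (racemic; all-trans isomer drawn; largely enolised), via open-chain Michael adduct 10 (not isolated)
Conditions: 9 (1.3 equiv), NaOMe (1.5 equiv), MeOH, reflux; then 1 M HCl, 0 °C
Reagents that add atoms: none
Why: Methoxide forms the soft malonate anion, which adds 1,4 to the enone β-carbon (ring A C1–C6 bond); the ketone enolate so formed is protonated by methanol and re-forms reversibly on the methyl side, and that enolate attacks one malonate ester carbonyl with loss of methoxide (ring A C4–C5 bond). The closest known reaction type is the Michael–Claisen annulation of enones with malonic esters to cyclohexane-1,3-diones. Ring A closes in a 6-exo-trig mode; closure through the benzyl-bearing α-carbon would give a four-membered ring and does not compete. Three stereocentres arise (the ester-, phenethyl- and benzyl-bearing carbons); the first and third are epimerisable under methoxide, so the all-trans isomer should prevail thermodynamically, but no control is needed because all three are destroyed on aromatization. The step needs conjugate rather than carbonyl addition, which the stabilised malonate anion and the reversibility of 1,2-addition secure, and it is pulled forward by irreversible deprotonation of the product to its β-diketone enolate, which is why more than one equivalent of base is used.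

Step 7
Reactants: 11 methyl 3-[4-(benzyloxy)benzyl]-2-{2-[3-(benzyloxy)phenyl]ethyl}-4,6-dioxocyclohexane-1-carboxylate
Product: 13 trans-4-[4-(benzyloxy)benzyl]-5-{2-[3-(benzyloxy)phenyl]ethyl}cyclohexane-1,3-dione (racemic), via beta-keto acid 12 (not isolated)
Conditions: 2 M NaOH aq., MeOH, reflux; then HCl to pH 1, 80 °C
Reagents that add atoms: none
Why: Saponification followed by acidification and warming decarboxylates the β-keto acid through the usual six-membered transition state (ester hydrolysis–decarboxylation), the dione being shielded as its enolate in base and the benzyl ethers being inert; the epimerisable benzyl-bearing centre should settle trans to its neighbour.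

Step 8
Reactants: 13 trans-4-[4-(benzyloxy)benzyl]-5-{2-[3-(benzyloxy)phenyl]ethyl}cyclohexane-1,3-dione
Product: 14 2-[4-(benzyloxy)benzyl]-1-{2-[3-(benzyloxy)phenyl]ethyl}-3,5-dimethoxybenzene
Conditions: I2 (2 equiv), MeOH, reflux
Reagents that add atoms: methanol, CO
Why: Iodine–methanol oxidative aromatization, a known conversion of cyclohexane-1,3-diones and cyclohexenones into aryl methyl ethers: HI formed in situ catalyses methyl enol ether formation at both carbonyls, α-iodination and loss of HI supply the missing unsaturation, and tautomerization gives the resorcinol dimethyl ether with both ring stereocentres erased.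

Step 9
Reactants: 14 2-[4-(benzyloxy)benzyl]-1-{2-[3-(benzyloxy)phenyl]ethyl}-3,5-dimethoxybenzene
Product: 15 3-{2-[2-(4-hydroxybenzyl)-3,5-dimethoxyphenyl]ethyl}phenol (target)
Conditions: H2 (1 atm), 10% Pd/C, EtOAc–MeOH, rt
Reagents that add atoms: none
Why: Catalytic hydrogenolysis cleaves both aryl benzyl ethers, whereas the aryl methyl ethers, the diarylmethane and the bibenzyl C–C bonds are stable under these mild conditions.

**Compound list**

1 | 3-(3-hydroxyphenyl)propanoic acid | OC(=O)CCc1cccc(O)c1 | starting material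
2 | benzyl 3-[3-(benzyloxy)phenyl]propanoate | O=C(CCc1cccc(OCc2ccccc2)c1)OCc1ccccc1 | intermediate
3 | 3-[3-(benzyloxy)phenyl]propan-1-ol | OCCCc1cccc(OCc2ccccc2)c1 | intermediate
4 | 3-[3-(benzyloxy)phenyl]propanal | O=CCCc1cccc(OCc2ccccc2)c1 | intermediate
5 | dimethyl (2-oxopropyl)phosphonate | CC(=O)CP(=O)(OC)OC | starting material
6 | 1-(benzyloxy)-4-(chloromethyl)benzene | ClCc1ccc(OCc2ccccc2)cc1 | starting material
7 | dimethyl {1-[4-(benzyloxy)phenyl]-3-oxobutan-2-yl}phosphonate (racemic) | CC(=O)C(Cc1ccc(OCc2ccccc2)cc1)P(=O)(OC)OC | intermediate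
8 | (E)-3-[4-(benzyloxy)benzyl]-6-[3-(benzyloxy)phenyl]hex-3-en-2-one | CC(=O)/C(Cc1ccc(OCc2ccccc2)cc1)=C/CCc1cccc(OCc2ccccc2)c1 | intermediate
9 | dimethyl malonate | COC(=O)CC(=O)OC | starting material
10 | dimethyl 2-{4-[4-(benzyloxy)benzyl]-1-[3-(benzyloxy)phenyl]-5-oxohexan-3-yl}propanedioate (racemic diastereomer mixture) | COC(=O)C(C(=O)OC)C(CCc1cccc(OCc2ccccc2)c1)C(Cc1ccc(OCc2ccccc2)cc1)C(C)=O | intermediate (not isolated)
11 | methyl 3-[4-(benzyloxy)benzyl]-2-{2-[3-(benzyloxy)phenyl]ethyl}-4,6-dioxocyclohexane-1-carboxylate (racemic; all-trans drawn) | COC(=O)[C@@H]1C(=O)CC(=O)[C@H](Cc2ccc(OCc3ccccc3)cc2)[C@H]1CCc1cccc(OCc2ccccc2)c1 | intermediate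
12 | 3-[4-(benzyloxy)benzyl]-2-{2-[3-(benzyloxy)phenyl]ethyl}-4,6-dioxocyclohexane-1-carboxylic acid (racemic; all-trans drawn) | OC(=O)[C@@H]1C(=O)CC(=O)[C@H](Cc2ccc(OCc3ccccc3)cc2)[C@H]1CCc1cccc(OCc2ccccc2)c1 | intermediate (not isolated)
13 | trans-4-[4-(benzyloxy)benzyl]-5-{2-[3-(benzyloxy)phenyl]ethyl}cyclohexane-1,3-dione (racemic) | O=C1CC(=O)[C@H](Cc2ccc(OCc3ccccc3)cc2)[C@@H](CCc2cccc(OCc3ccccc3)c2)C1 | intermediate
14 | 2-[4-(benzyloxy)benzyl]-1-{2-[3-(benzyloxy)phenyl]ethyl}-3,5-dimethoxybenzene | COc1cc(CCc2cccc(OCc3ccccc3)c2)c(Cc2ccc(OCc3ccccc3)cc2)c(OC)c1 | intermediate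
15 | 3-{2-[2-(4-hydroxybenzyl)-3,5-dimethoxyphenyl]ethyl}phenol | COc1cc(CCc2cccc(O)c2)c(Cc2ccc(O)cc2)c(OC)c1 | target

**Step count**

Total steps: 9. Longest linear sequence: 8 (steps 1, 2, 3, 5, 6, 7, 8, 9).

**Steps most likely to fail**

1. Step 6. Conjugate addition to the α,β-disubstituted enone may be slow. Methoxide could then deprotonate the γ-position and move the double bond out of conjugation, or the Claisen closure could stall at the open-chain stage. The fallback introduces the benzyl group after ring formation and sets out from aldehyde 4. Wittig olefination with 1-(triphenylphosphoranylidene)propan-2-one (CH2Cl2, rt) should give (E)-6-[3-(benzyloxy)phenyl]hex-3-en-2-one F1. Annulation of this unhindered enone with 9 (NaOMe, MeOH, reflux) should pass through dimethyl 2-{1-[3-(benzyloxy)phenyl]-5-oxohexan-3-yl}propanedioate F2 to methyl 2-{2-[3-(benzyloxy)phenyl]ethyl}-4,6-dioxocyclohexane-1-carboxylate F3. Aqueous NaOH and then HCl with warming should take F3 through 2-{2-[3-(benzyloxy)phenyl]ethyl}-4,6-dioxocyclohexane-1-carboxylic acid F4 to 5-{2-[3-(benzyloxy)phenyl]ethyl}cyclohexane-1,3-dione F5. Enol etherification (MeOH, HC(OMe)3, cat. TsOH) should give 5-{2-[3-(benzyloxy)phenyl]ethyl}-3-methoxycyclohex-2-en-1-one F6. Stork–Danheiser α′-alkylation (LDA, THF, −78 °C; then chloride 6, Bu4NI) should give trans-6-[4-(benzyloxy)benzyl]-5-{2-[3-(benzyloxy)phenyl]ethyl}-3-methoxycyclohex-2-en-1-one F7, the electrophile entering anti to the C5 chain. Hydrolysis of the enol ether (1 M HCl, THF, rt) comes back to the route at 13.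

2. Step 8. Oxidation may run ahead of enol ether formation, leaving phenolic monomethyl ethers. The electron-rich product ring may be iodinated, or HI may cleave the benzyl ethers. The fallback separates aromatization from methylation and sets out from 11. Bromination–dehydrobromination (Br2, 1 equiv, DMF, 0 → 80 °C), a known aromatization of 4,6-dioxocyclohexanecarboxylates, should give methyl 3-[4-(benzyloxy)benzyl]-2-{2-[3-(benzyloxy)phenyl]ethyl}-4,6-dihydroxybenzoate F8. Saponification (NaOH aq., MeOH, reflux) then acidification and warming should pass through 3-[4-(benzyloxy)benzyl]-2-{2-[3-(benzyloxy)phenyl]ethyl}-4,6-dihydroxybenzoic acid F9, which decarboxylates readily as a β-resorcylic acid, to 4-[4-(benzyloxy)benzyl]-5-{2-[3-(benzyloxy)phenyl]ethyl}benzene-1,3-diol F10. Methylation of both free phenols (MeI, K2CO3, acetone, reflux) comes back to the route at 14.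

3. Step 5. Olefination by the hindered α-branched phosphonate anion may be sluggish, so base-mediated self-condensation of the enolisable aldehyde or deacylation of the phosphonate could take over. The fallback is an aldol route that sets out from aldehyde 4. Commercial 4-(4-hydroxyphenyl)butan-2-one is benzylated (BnBr, K2CO3, acetone) to 4-[4-(benzyloxy)phenyl]butan-2-one F11. Silylation under equilibrating conditions (TMSCl, NaI, Et3N, MeCN) should give mainly the more substituted enol ether (Z)-({4-[4-(benzyloxy)phenyl]but-2-en-2-yl}oxy)trimethylsilane F12. Mukaiyama aldol addition to 4 (BF3·OEt2, CH2Cl2, −78 °C) should give 3-[4-(benzyloxy)benzyl]-6-[3-(benzyloxy)phenyl]-4-hydroxyhexan-2-one F13; linear aldol from any terminal enol ether is removed by chromatography at this stage. Acid-catalysed dehydration (cat. TsOH, toluene, 80 °C) comes back to the route at 8.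

**Further compounds**

F1 | step 6 | (E)-6-[3-(benzyloxy)phenyl]hex-3-en-2-one | CC(=O)/C=C/CCc1cccc(OCc2ccccc2)c1
F2 | step 6 | dimethyl 2-{1-[3-(benzyloxy)phenyl]-5-oxohexan-3-yl}propanedioate (racemic) | COC(=O)C(C(=O)OC)C(CCc1cccc(OCc2ccccc2)c1)CC(C)=O
F3 | step 6 | methyl 2-{2-[3-(benzyloxy)phenyl]ethyl}-4,6-dioxocyclohexane-1-carboxylate (racemic, trans) | COC(=O)[C@@H]1C(=O)CC(=O)C[C@H]1CCc1cccc(OCc2ccccc2)c1
F4 | step 6 | 2-{2-[3-(benzyloxy)phenyl]ethyl}-4,6-dioxocyclohexane-1-carboxylic acid (racemic, trans) | OC(=O)[C@@H]1C(=O)CC(=O)C[C@H]1CCc1cccc(OCc2ccccc2)c1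
F5 | step 6 | 5-{2-[3-(benzyloxy)phenyl]ethyl}cyclohexane-1,3-dione | O=C1CC(=O)CC(CCc2cccc(OCc3ccccc3)c2)C1
F6 | step 6 | 5-{2-[3-(benzyloxy)phenyl]ethyl}-3-methoxycyclohex-2-en-1-one (racemic) | COC1=CC(=O)CC(CCc2cccc(OCc3ccccc3)c2)C1
F7 | step 6 | trans-6-[4-(benzyloxy)benzyl]-5-{2-[3-(benzyloxy)phenyl]ethyl}-3-methoxycyclohex-2-en-1-one (racemic) | COC1=CC(=O)[C@H](Cc2ccc(OCc3ccccc3)cc2)[C@@H](CCc2cccc(OCc3ccccc3)c2)C1
F8 | step 8 | methyl 3-[4-(benzyloxy)benzyl]-2-{2-[3-(benzyloxy)phenyl]ethyl}-4,6-dihydroxybenzoate | COC(=O)c1c(O)cc(O)c(Cc2ccc(OCc3ccccc3)cc2)c1CCc1cccc(OCc2ccccc2)c1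
F9 | step 8 | 3-[4-(benzyloxy)benzyl]-2-{2-[3-(benzyloxy)phenyl]ethyl}-4,6-dihydroxybenzoic acid | OC(=O)c1c(O)cc(O)c(Cc2ccc(OCc3ccccc3)cc2)c1CCc1cccc(OCc2ccccc2)c1
F10 | step 8 | 4-[4-(benzyloxy)benzyl]-5-{2-[3-(benzyloxy)phenyl]ethyl}benzene-1,3-diol | Oc1cc(O)c(Cc2ccc(OCc3ccccc3)cc2)c(CCc2cccc(OCc3ccccc3)c2)c1
F11 | step 5 | 4-[4-(benzyloxy)phenyl]butan-2-one | CC(=O)CCc1ccc(OCc2ccccc2)cc1
F12 | step 5 | (Z)-({4-[4-(benzyloxy)phenyl]but-2-en-2-yl}oxy)trimethylsilane | C/C(O[Si](C)(C)C)=C/Cc1ccc(OCc2ccccc2)cc1
F13 | step 5 | 3-[4-(benzyloxy)benzyl]-6-[3-(benzyloxy)phenyl]-4-hydroxyhexan-2-one (racemic diastereomer mixture) | CC(=O)C(Cc1ccc(OCc2ccccc2)cc1)C(O)CCc1cccc(OCc2ccccc2)c1
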